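## Retrosynthetic overview

1. Marchantin C 26 ⇐ BBr3 demethylation of its di-O-methyl ether 25 (18-membered ring).
2. 25 ⇐ ring contraction of the 19-membered azacyclophane 22 by excision of the NH between two benzylic carbons (isodiazene, loss of N2); this closes the last ethano bridge (ring B to ring C).
3. 22 ⇐ macrocyclising double reductive amination of the open-chain dialdehyde 19 with ammonia (the only macrocyclisation).
4. 19 ⇐ hydrogenation of diaryl alkyne 18 ⇐ one-pot double Sonogashira of two diaryl ether iodides, 14 (rings A–O–B) and 7 (rings C–O–D), with ethynyltrimethylsilane (A-to-D bridge).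
5. 14 and 7 ⇐ SNAr diaryl ether syntheses on 4-fluorobenzaldehyde and 2-fluoro-3-methoxybenzaldehyde (each from ArM + DMF). The four benzene rings are bought; the macrocycle is made 19-membered, then contracted to 18.

Assumption: the target SMILES has no stereocentre and the 18-membered ring is conformationally mobile, so marchantin C is achiral and no stereocontrol is needed.

Ring labels:
- A = ring with OH ortho to the ether oxygen and para to its bridge carbon.
- B = para-phenylene.
- C = 1,2,3-trisubstituted ring (CH2, OAr, OH).
- D = meta-phenylene.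

## Route

Step 1
Reactants: 1 2-fluorophenol
Product: 2 2-fluoroanisole
Conditions: MeI, K2CO3, acetone, reflux
Reagents that add atoms: iodomethane CI
Why: Williamson O-methylation of the phenoxide gives the methyl ether, which serves both as protecting group and as part of the directing pattern for the next step.

Step 2
Reactants: 2 2-fluoroanisole; 3 N,N-dimethylformamide
Product: 5 2-fluoro-3-methoxybenzaldehyde, via aryllithium 4 (not isolated)
Conditions: n-BuLi, PMDTA, THF, −78 °C; then DMF, −78 °C to rt; aq. HCl
Reagents that add atoms: none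
Why: Directed ortho-metalation with the amine-activated base removes the most acidic C–H, the one next to fluorine, and the aryllithium is formylated by DMF (Bouveault formylation).

Step 3
Reactants: 5 2-fluoro-3-methoxybenzaldehyde; 6 3-iodophenol
Product: 7 2-(3-iodophenoxy)-3-methoxybenzaldehyde
Conditions: K2CO3, DMA, 130 °C
Reagents that add atoms: none
Why: SNAr of the phenoxide on the fluoride activated by the ortho-formyl group; the aryl iodide is inert without Cu or Pd.

Step 4
Reactants: 8 1-bromo-4-fluorobenzene; 3 N,N-dimethylformamide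
Product: 10 4-fluorobenzaldehyde, via Grignard reagent 9 (not isolated)
Conditions: Mg, THF, rt to 40 °C; then DMF, 0 °C; aq. HCl
Reagents that add atoms: none
Why: Magnesium inserts only into the C–Br bond and the Grignard reagent is formylated by DMF (Bouveault formylation).

Step 5
Reactants: 10 4-fluorobenzaldehyde; 11 catechol (2.5 equiv)
Product: 13 4-(2-methoxyphenoxy)benzaldehyde, via phenol 12 (not isolated)
Conditions: K2CO3, DMF, 100 °C, N2; then MeI (excess), rt to 40 °C
Reagents that add atoms: iodomethane CI
Why: SNAr of catechol monoanion on the para-formyl-activated fluoride (excess catechol keeps it to mono-arylation), then Williamson methylation of the remaining phenol in the same pot.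

Step 6
Reactants: 13 4-(2-methoxyphenoxy)benzaldehyde
Product: 14 4-(5-iodo-2-methoxyphenoxy)benzaldehyde
Conditions: NIS, TFA (cat.), MeCN, rt
Reagents that add atoms: N-iodosuccinimide O=C1CCC(=O)N1I
Why: Electrophilic aromatic iodination goes para to the methoxy group, the strongest donor, because the aryloxy oxygen is drained by the formyl-bearing ring and that ring is itself deactivated.

Step 7
Reactants: 14 4-(5-iodo-2-methoxyphenoxy)benzaldehyde; 15 ethynyltrimethylsilane; 7 2-(3-iodophenoxy)-3-methoxybenzaldehyde
Product: 18 2-[3-({3-(4-formylphenoxy)-4-methoxyphenyl}ethynyl)phenoxy]-3-methoxybenzaldehyde, via TMS-alkyne 16 (not isolated), via terminal alkyne 17 (not isolated)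
Conditions: PdCl2(PPh3)2 (5 mol %), CuI (10 mol %), Et3N, THF, rt; then 7, DBU, H2O (1 equiv), 60 °C
Reagents that add atoms: none
Why: Sonogashira coupling of 14 with the silyl alkyne, in situ DBU/water desilylation and a second Sonogashira coupling with 7 give the unsymmetrical diaryl alkyne; aldehydes tolerate these conditions.

Step 8
Reactants: 18 2-[3-({3-(4-formylphenoxy)-4-methoxyphenyl}ethynyl)phenoxy]-3-methoxybenzaldehyde
Product: 19 2-[3-(2-{3-(4-formylphenoxy)-4-methoxyphenyl}ethyl)phenoxy]-3-methoxybenzaldehyde
Conditions: H2 (1 atm), 10% Pd/C, Ph2S (cat.), EtOAc, rt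
Reagents that add atoms: none
Why: Chemoselective heterogeneous hydrogenation; the sulfide-poisoned catalyst saturates the alkyne to CH2CH2 but leaves aromatic aldehydes and aryl C–O bonds untouched.

Step 9
Reactants: 19 2-[3-(2-{3-(4-formylphenoxy)-4-methoxyphenyl}ethyl)phenoxy]-3-methoxybenzaldehyde
Product: 22 19-membered azacyclophane (ring B–CH2–NH–CH2–ring C), via amino aldehyde 20 (not isolated), via macrocyclic imine 21 (not isolated)
Conditions: NH4OAc (1.5 equiv), NaBH(OAc)3 (4 equiv), AcOH (1 equiv), THF/DCE, rt, 19 added by syringe pump (final 2 mM)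
Reagents that add atoms: ammonium acetate CC(=O)[O-].[NH4+]
Why: Double reductive amination with ammonia: the first aldehyde becomes a primary benzylamine, which is far more nucleophilic than ammonia and condenses intramolecularly with the second aldehyde under high dilution, and the iminium is reduced faster than an aryl aldehyde (either aldehyde may react first; both paths converge on 22).

Step 10
Reactants: 22 19-membered azacyclophane
Product: 25 marchantin C di-O-methyl ether, via N-benzyloxy hydrazide 23 (not isolated), via isodiazene 24 (not isolated)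
Conditions: N-(benzyloxy)-N-(pivaloyloxy)-4-(trifluoromethyl)benzamide (1.5 equiv), THF, 45 °C, 0.01 M
Reagents that add atoms: none
Why: Proposed new method: nitrogen-deletion ring contraction of a 19-membered bis-benzylic azacyclophane: the amine attacks the electrophilic nitrogen of the anomeric amide (pivalate leaves), hydrazide 23 fragments by shift of the benzyloxy group to the acyl carbon to release isodiazene 24, and loss of N2 leaves a tethered singlet pair of two stabilised benzylic radicals born at bonding distance that collapses to the CH2–CH2 bond (19 → 18, stepwise radical, not concerted), with dilution suppressing tetrazene formation; the closest known reaction type is isodiazene nitrogen deletion of acyclic dibenzylamines and small or medium cyclic amines, which to my knowledge has not been shown on a macrocyclic azacyclophane of this kind.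

Step 11
Reactants: 25 marchantin C di-O-methyl ether
Product: 26 marchantin C
Conditions: BBr3 (6 equiv), CH2Cl2, −78 °C to rt; then H2O
Reagents that add atoms: none
Why: Lewis-acid cleavage of the two aryl methyl ethers by BBr3; the diaryl ether bonds are not cleaved.

## Compound list

1 | 2-fluorophenol | Oc1ccccc1F | starting material
2 | 2-fluoroanisole | COc1ccccc1F | intermediate
3 | N,N-dimethylformamide | CN(C)C=O | starting material
4 | (2-fluoro-3-methoxyphenyl)lithium (formed in situ) | COc1cccc([Li])c1F | intermediate
5 | 2-fluoro-3-methoxybenzaldehyde | COc1cccc(C=O)c1F | intermediate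
6 | 3-iodophenol | Oc1cccc(I)c1 | starting material
7 | 2-(3-iodophenoxy)-3-methoxybenzaldehyde | COc1cccc(C=O)c1Oc1cccc(I)c1 | intermediate
8 | 1-bromo-4-fluorobenzene | Fc1ccc(Br)cc1 | starting material
9 | 4-fluorophenylmagnesium bromide (formed in situ) | Fc1ccc([Mg]Br)cc1 | intermediate
10 | 4-fluorobenzaldehyde | O=Cc1ccc(F)cc1 | intermediate
11 | catechol | Oc1ccccc1O | starting material
12 | 4-(2-hydroxyphenoxy)benzaldehyde (formed in situ) | O=Cc1ccc(Oc2ccccc2O)cc1 | intermediate
13 | 4-(2-methoxyphenoxy)benzaldehyde | COc1ccccc1Oc1ccc(C=O)cc1 | intermediate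
14 | 4-(5-iodo-2-methoxyphenoxy)benzaldehyde | COc1ccc(I)cc1Oc1ccc(C=O)cc1 | intermediate
15 | ethynyltrimethylsilane | C#C[Si](C)(C)C | starting material
16 | 4-{2-methoxy-5-[(trimethylsilyl)ethynyl]phenoxy}benzaldehyde (formed in situ) | COc1ccc(C#C[Si](C)(C)C)cc1Oc1ccc(C=O)cc1 | intermediate
17 | 4-(5-ethynyl-2-methoxyphenoxy)benzaldehyde (formed in situ) | COc1ccc(C#C)cc1Oc1ccc(C=O)cc1 | intermediate
18 | 2-[3-({3-(4-formylphenoxy)-4-methoxyphenyl}ethynyl)phenoxy]-3-methoxybenzaldehyde | COc1ccc(C#Cc2cccc(Oc3c(C=O)cccc3OC)c2)cc1Oc1ccc(C=O)cc1 | intermediate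
19 | 2-[3-(2-{3-(4-formylphenoxy)-4-methoxyphenyl}ethyl)phenoxy]-3-methoxybenzaldehyde | COc1ccc(CCc2cccc(Oc3c(C=O)cccc3OC)c2)cc1Oc1ccc(C=O)cc1 | intermediate
20 | 2-[3-(2-{3-[4-(aminomethyl)phenoxy]-4-methoxyphenyl}ethyl)phenoxy]-3-methoxybenzaldehyde (formed in situ) | COc1ccc(CCc2cccc(Oc3c(C=O)cccc3OC)c2)cc1Oc1ccc(CN)cc1 | intermediate
21 | macrocyclic imine, ring B–CH2–N=CH–ring C, 19-membered, C=N geometry not defined (formed in situ) | COc1ccc2cc1Oc1ccc(cc1)CN=Cc1cccc(OC)c1Oc1cccc(c1)CC2 | intermediate
22 | 19-membered azacyclophane: marchantin C di-O-methyl ether with NH inserted between the two CH2 groups of the B–C bridge | COc1ccc2cc1Oc1ccc(cc1)CNCc1cccc(OC)c1Oc1cccc(c1)CC2 | intermediate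
23 | N-benzyloxy-N-[4-(trifluoromethyl)benzoyl] hydrazide of 22 at the ring nitrogen (formed in situ) | COc1ccc2cc1Oc1ccc(cc1)CN(N(OCc3ccccc3)C(=O)c3ccc(cc3)C(F)(F)F)Cc1cccc(OC)c1Oc1cccc(c1)CC2 | intermediate
24 | isodiazene (1,1-diazene) of 22 (formed in situ) | COc1ccc2cc1Oc1ccc(cc1)C[N+](=[N-])Cc1cccc(OC)c1Oc1cccc(c1)CC2 | intermediate
25 | marchantin C di-O-methyl ether | COc1ccc2cc1Oc1ccc(cc1)CCc1cccc(OC)c1Oc1cccc(c1)CC2 | intermediate
26 | marchantin C | Oc1ccc2cc1Oc1ccc(cc1)CCc1cccc(O)c1Oc1cccc(c1)CC2 | target

## Step count and risks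

Total steps: 11. Longest linear sequence: 8 steps (steps 1–3 then 7–11, or equally steps 4–6 then 7–11).

Three steps most likely to fail:

**Step 9 (macrocyclising double reductive amination with ammonia).** Risks are oligomers, the open-chain diamine and aldehyde reduction. The fallback sets out from 19 and replaces reductive amination by a sulfonamide double alkylation. NaBH4 in MeOH/THF gives the diol F1. PBr3 in CH2Cl2 at 0 °C gives the bis(benzyl bromide) F2. 2-Nitrobenzenesulfonamide with Cs2CO3 in DMF at 60 °C under high dilution gives the N-nosyl azacyclophane F3. PhSH with K2CO3 in MeCN removes the nosyl group and the route is rejoined at 22.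

**Step 10 (the proposed nitrogen-deletion ring contraction).** Risks are that the isodiazene isomerises to a hydrazone or dimerises to a tetrazene, or that the tethered radical pair couples between molecules. The fallback uses known chemistry and sets out from 19, bypassing 22. Intramolecular McMurry coupling (TiCl4, Zn, pyridine, THF, reflux, syringe-pump addition) gives the macrocyclic (Z)-stilbene F4; any E isomer converges. Hydrogenation (H2, Pd/C, EtOAc) gives the saturated bridge and the route is rejoined at 25.

**Step 7 (one-pot double Sonogashira).** Risks are Glaser homocoupling of 17 and scrambling to symmetrical diaryl alkynes. The fallback sets out from 7 and 14 and builds the bridge by a Heck reaction. Suzuki–Miyaura vinylation of 7 with potassium vinyltrifluoroborate (PdCl2(dppf), Cs2CO3, THF/H2O, 80 °C) gives 3-methoxy-2-(3-vinylphenoxy)benzaldehyde F5. Heck coupling of F5 with 14 (Pd(OAc)2, P(o-tol)3, Et3N, DMF, 100 °C) gives the (E)-stilbene dialdehyde F6. Hydrogenation under the step 8 conditions rejoins the route at 19.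

## Further compounds

F1 | step 9 | diol: 19 with both CHO groups reduced to CH2OH | COc1ccc(CCc2cccc(Oc3c(CO)cccc3OC)c2)cc1Oc1ccc(CO)cc1
F2 | step 9 | bis(benzyl bromide): 19 with both CHO groups replaced by CH2Br | COc1ccc(CCc2cccc(Oc3c(CBr)cccc3OC)c2)cc1Oc1ccc(CBr)cc1
F3 | step 9 | N-(2-nitrobenzenesulfonyl) derivative of azacyclophane 22 | COc1ccc2cc1Oc1ccc(cc1)CN(S(=O)(=O)c3ccccc3[N+](=O)[O-])Cc1cccc(OC)c1Oc1cccc(c1)CC2
F4 | step 10 | macrocyclic (Z)-stilbene: 25 with CH=CH in place of the B–C CH2CH2 bridge | COc1ccc2cc1Oc1ccc(cc1)/C=C\c1cccc(OC)c1Oc1cccc(c1)CC2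
F5 | step 7 | 3-methoxy-2-(3-vinylphenoxy)benzaldehyde | COc1cccc(C=O)c1Oc1cccc(C=C)c1
F6 | step 7 | (E)-stilbene dialdehyde: 19 with (E)-CH=CH in place of the A–D CH2CH2 bridge | COc1ccc(/C=C/c2cccc(Oc3c(C=O)cccc3OC)c2)cc1Oc1ccc(C=O)cc1
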